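## Retrosynthetic overview

1. The tetronic acid ring is the only ring made and is made last: the enolate of methyl propanoate is C-acylated by the acetonide-masked (S)-α-hydroxy acid (dioxolanone 17), followed by lactonisation. C5 comes from the acetonide of L-malic acid (15).
2. The key CH2–C(Me)= bond is formed by a light-driven, nickel-catalysed decarboxylative syn-hydroalkylation of the methyl-capped dienyne 14 with the redox-active ester of 15; this also sets the 2E alkene.
3. Dienyne 14 comes from a Horner–Wadsworth–Emmons reaction of the (E)-enal 9 with a but-2-ynylphosphonate; 9 comes from a Wittig reaction on aldehyde 7.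
4. Aldehyde 7 comes from a Heck reaction of bromide 5 with allyl alcohol; 5 comes from furan-3-yllithium and 4-bromofuran-2-carbaldehyde, then ionic deoxygenation.
5. Both furan rings and the dioxolanone ring are bought.

Assumption: 15, the acetonide of L-malic acid, is bought as such (a catalogue compound; one step from L-malic acid and 2,2-dimethoxypropane if it must be made). The target is read from the SMILES as 5S with all three chain alkenes E.

## Route

Step 1
Reactants: 1 3-bromofuran; 2 4-bromofuran-2-carbaldehyde
Product: 5 4-bromo-2-(furan-3-ylmethyl)furan, via furan-3-yllithium 3 (not isolated), via bis-furyl carbinol 4 (not isolated)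
Conditions: n-BuLi, Et2O, −78 °C; add 2, −78 °C; then CH2Cl2, Et3SiH (4 equiv), CF3CO2H (6 equiv), −78 → 0 °C
Reagents that add atoms: none
Why: Bromine–lithium exchange gives furan-3-yllithium, which at −78 °C adds to the aldehyde faster than it isomerises or exchanges with the ring bromide; the doubly heteroaryl-stabilised carbinol is then deoxygenated by ionic hydrogenation (Et3SiH/CF3CO2H), so no stereocenter remains.

Step 2
Reactants: 5 4-bromo-2-(furan-3-ylmethyl)furan; 6 prop-2-en-1-ol
Product: 7 3-[5-(furan-3-ylmethyl)furan-3-yl]propanal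
Conditions: Pd(OAc)2 (5 mol%), n-Bu4NCl, NaHCO3, DMF, 80 °C
Reagents that add atoms: none
Why: Heck reaction with allyl alcohol under Jeffery conditions: arylation at the alkene terminus, β-hydride elimination toward the carbinol carbon and enol-to-aldehyde tautomerisation give the 3-arylpropanal directly.

Step 3
Reactants: 7 3-[5-(furan-3-ylmethyl)furan-3-yl]propanal; 8 2-(triphenyl-λ5-phosphanylidene)propanal
Product: 9 (2E)-5-[5-(furan-3-ylmethyl)furan-3-yl]-2-methylpent-2-enal
Conditions: toluene, 90 °C
Reagents that add atoms: none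
Why: Wittig olefination with a stabilised ylide gives the (E)-trisubstituted enal (typically >95:5), and the α-branched enal product is too unreactive to olefinate a second time.

Step 4
Reactants: 10 1-bromobut-2-yne; 11 triethyl phosphite
Product: 12 diethyl but-2-yn-1-ylphosphonate
Conditions: neat, 120 °C, bromoethane distilled off
Reagents that add atoms: none
Why: Michaelis–Arbuzov reaction at the primary propargylic bromide (SN2 at CH2, then dealkylation of the phosphonium by bromide).

Step 5
Reactants: 12 diethyl but-2-yn-1-ylphosphonate; 9 (2E)-5-[5-(furan-3-ylmethyl)furan-3-yl]-2-methylpent-2-enal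
Product: 14 2-(furan-3-ylmethyl)-4-[(3E,5E)-4-methylnona-3,5-dien-7-yn-1-yl]furan, via lithiated phosphonate 13 (not isolated)
Conditions: LiN(SiMe3)2, THF, −78 °C; add 9, −78 → 0 °C
Reagents that add atoms: none
Why: Horner–Wadsworth–Emmons olefination of the enal with the propargylic phosphonate anion gives the new disubstituted alkene mainly E (minor 5Z isomer removed by chromatography); the existing E-trisubstituted alkene is not touched.

Step 6
Reactants: 15 2-[(4S)-2,2-dimethyl-5-oxo-1,3-dioxolan-4-yl]acetic acid; 14 2-(furan-3-ylmethyl)-4-[(3E,5E)-4-methylnona-3,5-dien-7-yn-1-yl]furan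
Product: 17 (5S)-5-[(2E,4E,6E)-9-[5-(furan-3-ylmethyl)furan-3-yl]-2,6-dimethylnona-2,4,6-trien-1-yl]-2,2-dimethyl-1,3-dioxolan-4-one, via redox-active ester 16 (not isolated)
Conditions: 15 (1.5 equiv), N-hydroxyphthalimide, N,N'-diisopropylcarbodiimide, DMA, 23 °C, 2 h; then 14 (1.0 equiv), NiBr2·DME (10 mol%), 4,4'-di-tert-butyl-2,2'-bipyridine (12 mol%), diethyl 2,6-dimethyl-1,4-dihydropyridine-3,5-dicarboxylate (Hantzsch ester, 2 equiv), degassed, 427 nm LEDs, 20 °C
Reagents that add atoms: none
Why: Proposed new method: photocatalyst-free, nickel-catalysed decarboxylative syn-hydroalkylation of a methyl-capped conjugated dienyne. Excitation of the Hantzsch ester/N-acyloxyphthalimide donor–acceptor pair releases CO2, phthalimide anion and the primary radical β to the stereocenter; bipyridine-ligated low-valent nickel captures it, and the alkyl–nickel bond adds syn across the alkyne with the new C–C bond at the methyl-bearing carbon remote from the diene (nickel ends on the carbon next to the alkene, stabilised by eta-3 dienyl coordination, the known alkene-directing effect of 1,3-enynes). Protonolysis of the alkenyl–nickel bond with retention by the Hantzsch pyridinium gives the 2E alkene, and the dihydropyridyl radical returns nickel to its low-valent state. The stereocenter is not the radical carbon and is carried unchanged from 15 (as in nickel couplings of aspartate-derived redox-active esters), and no triplet sensitiser is present to scramble the triene. Closest known reaction types: photoredox/nickel decarboxylative hydroalkylation of simple alkynes, and donor–acceptor-complex nickel cross-coupling of redox-active esters with aryl halides.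

Step 7
Reactants: 17 (5S)-5-[(2E,4E,6E)-9-[5-(furan-3-ylmethyl)furan-3-yl]-2,6-dimethylnona-2,4,6-trien-1-yl]-2,2-dimethyl-1,3-dioxolan-4-one; 18 methyl propanoate
Product: 21 (5S)-5-[(2E,4E,6E)-9-[5-(furan-3-ylmethyl)furan-3-yl]-2,6-dimethylnona-2,4,6-trien-1-yl]-4-hydroxy-3-methylfuran-2(5H)-one, via lithium ester enolate 19 (not isolated), via open keto ester 20 (not isolated)
Conditions: LiN(i-Pr)2 (3.0 equiv), 18 (3.2 equiv), THF, −78 °C; add 17, −78 → 0 °C; MeOH, 23 °C; cold 1 M HCl work-up
Reagents that add atoms: none
Why: Claisen-type C-acylation of the ester enolate by the activated dioxolanone, loss of acetone, and lactonisation of the γ-alkoxide onto the methyl ester (the dioxolanone route to tetronic acids). No new stereocenter is formed: C5 is carried from 15 because addition to the activated carbonyl at −78 °C outruns α-deprotonation and the β-keto ester enolate then shields the adjacent C–H.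

## Compound list

1 | 3-bromofuran | Brc1ccoc1 | starting material
2 | 4-bromofuran-2-carbaldehyde | O=Cc1cc(Br)co1 | starting material
3 | furan-3-yllithium | [Li]c1ccoc1 | intermediate
4 | (4-bromofuran-2-yl)(furan-3-yl)methanol (racemic, formed as its lithium alkoxide) | OC(c1cc(Br)co1)c1ccoc1 | intermediate
5 | 4-bromo-2-(furan-3-ylmethyl)furan | Brc1coc(Cc2ccoc2)c1 | intermediate
6 | prop-2-en-1-ol (allyl alcohol) | C=CCO | starting material
7 | 3-[5-(furan-3-ylmethyl)furan-3-yl]propanal | O=CCCc1coc(Cc2ccoc2)c1 | intermediate
8 | 2-(triphenyl-λ5-phosphanylidene)propanal | CC(C=O)=P(c1ccccc1)(c1ccccc1)c1ccccc1 | starting material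
9 | (2E)-5-[5-(furan-3-ylmethyl)furan-3-yl]-2-methylpent-2-enal | O=C/C(C)=C/CCc1coc(Cc2ccoc2)c1 | intermediate
10 | 1-bromobut-2-yne | CC#CCBr | starting material
11 | triethyl phosphite | CCOP(OCC)OCC | starting material
12 | diethyl but-2-yn-1-ylphosphonate | CC#CCP(=O)(OCC)OCC | intermediate
13 | lithium salt of the carbanion of 12 (lithiated phosphonate) | [Li+].CC#C[CH-]P(=O)(OCC)OCC | intermediate
14 | 2-(furan-3-ylmethyl)-4-[(3E,5E)-4-methylnona-3,5-dien-7-yn-1-yl]furan | CC#C/C=C/C(C)=C/CCc1coc(Cc2ccoc2)c1 | intermediate
15 | 2-[(4S)-2,2-dimethyl-5-oxo-1,3-dioxolan-4-yl]acetic acid (acetonide of L-malic acid) | CC1(C)OC(=O)[C@H](CC(=O)O)O1 | starting material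
16 | 1,3-dioxoisoindolin-2-yl 2-[(4S)-2,2-dimethyl-5-oxo-1,3-dioxolan-4-yl]acetate (redox-active ester) | CC1(C)OC(=O)[C@H](CC(=O)ON2C(=O)c3ccccc3C2=O)O1 | intermediate
17 | (5S)-5-[(2E,4E,6E)-9-[5-(furan-3-ylmethyl)furan-3-yl]-2,6-dimethylnona-2,4,6-trien-1-yl]-2,2-dimethyl-1,3-dioxolan-4-one | CC1(C)OC(=O)[C@H](C/C(C)=C/C=C/C(C)=C/CCc2coc(Cc3ccoc3)c2)O1 | intermediate
18 | methyl propanoate | CCC(=O)OC | starting material
19 | lithium enolate of methyl propanoate | CC=C(OC)O[Li] | intermediate
20 | methyl (4S,6E,8E,10E)-13-[5-(furan-3-ylmethyl)furan-3-yl]-4-hydroxy-2,6,10-trimethyl-3-oxotrideca-6,8,10-trienoate (both C2 epimers, formed as its lithium salt) | COC(=O)C(C)C(=O)[C@@H](O)C/C(C)=C/C=C/C(C)=C/CCc1coc(Cc2ccoc2)c1 | intermediate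
21 | (5S)-5-[(2E,4E,6E)-9-[5-(furan-3-ylmethyl)furan-3-yl]-2,6-dimethylnona-2,4,6-trien-1-yl]-4-hydroxy-3-methylfuran-2(5H)-one | CC1=C(O)[C@H](C/C(C)=C/C=C/C(C)=C/CCc2coc(Cc3ccoc3)c2)OC1=O | target

## Step count and risks

Total steps: 7. Longest linear sequence: 6 (steps 1, 2, 3, 5, 6, 7); step 4 is a one-step side branch.

**Step 6 (the proposed new reaction).** It can fail through attack at the wrong alkyne carbon, loss of 2E geometry by isomerisation of the alkenyl–nickel species, simple reduction of the radical by the Hantzsch ester, or over-alkylation of the product triene. The fallback uses known chemistry and sets out from 14. Syn-hydrozirconation with Cp2Zr(H)Cl (THF, 23 °C, zirconium at the less hindered methyl-bearing carbon) and iodinolysis (I2, 0 °C) give 2-(furan-3-ylmethyl)-4-[(3E,5E,7E)-8-iodo-4-methylnona-3,5,7-trien-1-yl]furan F1. The redox-active ester 16, now isolated from 15 (N-hydroxyphthalimide, N,N'-diisopropylcarbodiimide, CH2Cl2), is then joined to F1 by the established nickel-electrocatalytic decarboxylative alkenylation (NiCl2·6H2O, 2,2'-bipyridine, AgNO3, Mg anode, carbon cathode, DMF, constant current, 23 °C). This comes back to the route at 17.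

**Step 7.** The risks are partial loss of configuration at C5 if the enolate deprotonates the dioxolanone before adding to it, and incomplete lactonisation; the enantiomeric ratio of 21 should be checked by chiral HPLC. The fallback sets out from 17. Methanolysis (catalytic K2CO3, MeOH, 0 °C) gives methyl (2S,4E,6E,8E)-11-[5-(furan-3-ylmethyl)furan-3-yl]-2-hydroxy-4,8-dimethylundeca-4,6,8-trienoate F2. Acylation with propanoyl chloride (pyridine, DMAP, CH2Cl2, 0 °C) gives methyl (2S,4E,6E,8E)-11-[5-(furan-3-ylmethyl)furan-3-yl]-4,8-dimethyl-2-(propanoyloxy)undeca-4,6,8-trienoate F3. Dieckmann cyclisation (LiN(SiMe3)2, 2.2 equiv, THF, −78 → 0 °C), which is known to preserve the α-oxygenated stereocenter, comes back to the route at 21.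

**Step 2.** Oxidative addition to the electron-rich 3-bromofuran unit is slow, and branched aldehyde, aldol products or direct arylation of a furan C–H can compete. The fallback sets out from 5. Negishi coupling with commercial [2-(1,3-dioxolan-2-yl)ethyl]zinc bromide, BrZnCH2CH2CH(OCH2CH2O), using Pd(OAc)2/SPhos in THF at 50 °C gives 2-{2-[5-(furan-3-ylmethyl)furan-3-yl]ethyl}-1,3-dioxolane F4. Mild acetal hydrolysis (pyridinium p-toluenesulfonate, acetone/water, 50 °C) comes back to the route at 7.

## Further compounds

F1 | step 6 | 2-(furan-3-ylmethyl)-4-[(3E,5E,7E)-8-iodo-4-methylnona-3,5,7-trien-1-yl]furan | I/C(C)=C/C=C/C(C)=C/CCc1coc(Cc2ccoc2)c1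
F2 | step 7 | methyl (2S,4E,6E,8E)-11-[5-(furan-3-ylmethyl)furan-3-yl]-2-hydroxy-4,8-dimethylundeca-4,6,8-trienoate | COC(=O)[C@@H](O)C/C(C)=C/C=C/C(C)=C/CCc1coc(Cc2ccoc2)c1
F3 | step 7 | methyl (2S,4E,6E,8E)-11-[5-(furan-3-ylmethyl)furan-3-yl]-4,8-dimethyl-2-(propanoyloxy)undeca-4,6,8-trienoate | COC(=O)[C@@H](OC(=O)CC)C/C(C)=C/C=C/C(C)=C/CCc1coc(Cc2ccoc2)c1
F4 | step 2 | 2-{2-[5-(furan-3-ylmethyl)furan-3-yl]ethyl}-1,3-dioxolane | C1COC(CCc2coc(Cc3ccoc3)c2)O1
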